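The target is a C2-symmetric 7,7'-dihydroxy-9,9'-epoxylignan, (7S,8R,8'R,7'S) by its SMILES (lignan numbering: C7/C7' carbinols, C8/C8' = ring C3/C4). Both phenols are unmasked last, both carbinols come from catalyst-controlled reduction of a trans-3,4-bis(aroyl)tetrahydrofuran, and both aryl–C(=O) bonds are cut to a bis-Weinreb amide plus two guaiacyl lithium units.
Feature used: in the tetrahydrofuran (O1, C2, C3, C4, C5) the only ring stereocentres are the neighbours C3 and C4, each bearing an exocyclic carbon at the carbonyl oxidation level. The C3–C4 bond is therefore the α,α' bond of a 1,4-dicarbonyl compound whose α-carbons are already linked through C2–O1–C5.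
Key disconnection: C3–C4, by ring-closing oxidative coupling of the bis-enolate of an acyclic bis(N-acyl oxazolidinone) made from 3,3'-oxydipropanoic acid and (R)-4-benzyl-1,3-oxazolidin-2-one.
Ring order: the tetrahydrofuran is the only ring made (key step); the two guaiacyl rings are bought as 4-bromo-2-methoxyphenol and attached to both acyl carbons in one operation.
Key step: step 3

Step 1
Reactants: 1 3,3'-oxydipropanoic acid
Product: 2 3,3'-oxydipropanoyl dichloride
Conditions: (COCl)2 (2.5 equiv), DMF (cat.), CH2Cl2, 0 °C to rt; evaporate, use crude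
Reagents that add atoms: oxalyl chloride, ClC(=O)C(=O)Cl
Why: Conversion of a carboxylic acid into its chloride with oxalyl chloride under catalysis by DMF (Vilsmeier-type activation) is routine, and the dialkyl ether is inert under these conditions.

Step 2
Reactants: 2 3,3'-oxydipropanoyl dichloride; 3 (R)-4-benzyl-1,3-oxazolidin-2-one
Product: 5 (4R,4'R)-3,3'-(3,3'-oxydipropanoyl)bis(4-benzyl-1,3-oxazolidin-2-one), via N-lithio oxazolidinone 4 (not isolated)
Conditions: 3 (2.1 equiv), n-BuLi (2.05 equiv), THF, −78 °C; then 2 (1.0 equiv), −78 to 0 °C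
Reagents that add atoms: none
Why: N-Acylation of a lithiated oxazolidinone with an acid chloride is the standard entry to N-acyl oxazolidinones and should be fast enough at −78 °C to outrun base-induced β-elimination of the β-alkoxy acyl chloride, while the auxiliary stereocentre is not touched.

Step 3
Reactants: 5 (4R,4'R)-3,3'-(3,3'-oxydipropanoyl)bis(4-benzyl-1,3-oxazolidin-2-one)
Product: 7 (4R,4'R)-3,3'-[(3R,4R)-tetrahydrofuran-3,4-diyldicarbonyl]bis(4-benzyl-1,3-oxazolidin-2-one), via dilithium bis(Z-enolate) 6 (not isolated)
Conditions: 5 added to LiN(i-Pr)2 (2.2 equiv), THF, −78 °C; then CuCl2 (2.5 equiv) in DMF, −78 to −40 °C, high dilution (about 0.02 M)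
Reagents that add atoms: none
Why: Double deprotonation should give the chelated dilithium bis(Z-enolate) 6; one-electron oxidation of one enolate by CuCl2 (divalent copper) gives an α-carbonyl radical that adds to the α-carbon of the second enolate, and a second CuCl2 oxidises the resulting radical anion to the neutral 1,4-dicarbonyl compound. The closest known reaction type is the oxidative coupling of N-acyl oxazolidinone enolates to trans-2,3-disubstituted succinic acid derivatives, including its ring-closing form that gives trans-cycloalkane-1,2-dicarbonyl compounds; here the tether is an ether, so the enolates carry a β-alkoxy group. The tetrahydrofuran closes by 5-exo-trig attack of the C3 radical on the C4=C(OLi) enolate bond, the CH2–O–CH2 tether holding the two carbons 1,5 to each other. C3 and C4 are each set by the benzyl group of their own (R)-oxazolidinone, which shields one face of the chelated Z-enolate so that the new bond forms on the opposite face, as in auxiliary-controlled alkylation; with two identical auxiliaries both centres are expected to come out R, which is the trans ring. The step needs facial selectivity at both carbons and ring closure in preference to β-elimination of the ether oxygen or intermolecular coupling: the matched auxiliaries and the thermodynamic preference for the trans-diacyl ring serve the first, and the low temperature, the chelated enolates and high dilution serve the second.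

Step 4
Reactants: 7 (4R,4'R)-3,3'-[(3R,4R)-tetrahydrofuran-3,4-diyldicarbonyl]bis(4-benzyl-1,3-oxazolidin-2-one)
Product: 8 (3R,4R)-N3,N4-dimethoxy-N3,N4-dimethyltetrahydrofuran-3,4-dicarboxamide
Conditions: MeNH(OMe)·HCl (6 equiv), AlMe3 (6 equiv), CH2Cl2, −15 °C to rt; aq. potassium sodium tartrate work-up; auxiliary 3 recovered
Reagents that add atoms: N,O-dimethylhydroxylamine hydrochloride, CNOC.Cl
Why: Aminolysis of an N-acyl oxazolidinone with the aluminium amide made from AlMe3 and MeNH(OMe)·HCl (Weinreb transamidation) attacks the exocyclic carbonyl, here assisted by coordination of aluminium to the ring oxygen β to each carbonyl, and being non-basic it should leave C3 and C4 as set.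

Step 5
Reactants: 9 4-bromo-2-methoxyphenol
Product: 10 (4-bromo-2-methoxyphenoxy)(tert-butyl)dimethylsilane
Conditions: TBSCl (1.2 equiv), imidazole (2.0 equiv), DMF, rt
Reagents that add atoms: tert-butyldimethylsilyl chloride (TBSCl), CC(C)(C)[Si](C)(C)Cl
Why: Silylation of a phenol with TBSCl and imidazole is routine and masks the acidic OH so that the bromide can undergo bromine–lithium exchange in the next step.

Step 6
Reactants: 8 (3R,4R)-N3,N4-dimethoxy-N3,N4-dimethyltetrahydrofuran-3,4-dicarboxamide; 10 (4-bromo-2-methoxyphenoxy)(tert-butyl)dimethylsilane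
Product: 13 (3R,4R)-3,4-bis[4-(tert-butyldimethylsilyloxy)-3-methoxybenzoyl]tetrahydrofuran, via aryllithium 11 (not isolated), via dilithium bis-hemiaminal adduct 12 (not isolated)
Conditions: 10 (2.3 equiv), n-BuLi (2.2 equiv), THF, −78 °C; then 8 (1.0 equiv), −78 °C; AcOH in THF, −78 °C, then water
Reagents that add atoms: none
Why: Bromine–lithium exchange on 10 gives aryllithium 11, which adds once to each N-methoxy-N-methyl amide to give the lithium-chelated tetrahedral adduct 12 that only collapses to the ketone on the acidic quench (Weinreb ketone synthesis), so over-addition is blocked, and the absence of excess base at −78 °C together with the acidic quench should keep C3 and C4 from enolising.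

Step 7
Reactants: 13 (3R,4R)-3,4-bis[4-(tert-butyldimethylsilyloxy)-3-methoxybenzoyl]tetrahydrofuran
Product: 14 (S,S)-[(3R,4R)-tetrahydrofuran-3,4-diyl]bis{[4-(tert-butyldimethylsilyloxy)-3-methoxyphenyl]methanol}
Conditions: (R)-Me-CBS oxazaborolidine [(3aR)-1-methyl-3,3-diphenyl-3a,4,5,6-tetrahydropyrrolo[1,2-c][1,3,2]oxazaborole, 0.4 equiv], BH3·SMe2 (2.4 equiv), THF, −20 °C; MeOH quench
Reagents that add atoms: none
Why: In this Corey–Bakshi–Shibata reduction the (R)-oxazaborolidine delivers hydride to the face that gives the (S)-carbinol when aryl is the larger ketone substituent, which sets C7 and C7' alike because the two ketones of the C2-symmetric diketone are homotopic, and a Felkin–Anh analysis with the substituted ring carbon as the large α-group points to the same (7S,8R) relationship, so catalyst and substrate control are expected to be matched.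

Step 8
Reactants: 14 (S,S)-[(3R,4R)-tetrahydrofuran-3,4-diyl]bis{[4-(tert-butyldimethylsilyloxy)-3-methoxyphenyl]methanol}
Product: 15 (S,S)-[(3R,4R)-tetrahydrofuran-3,4-diyl]bis[(4-hydroxy-3-methoxyphenyl)methanol], the target CNP0157038.3
Conditions: Bu4NF (2.4 equiv), AcOH (2.4 equiv), THF, 0 °C
Reagents that add atoms: none
Why: Fluoride-mediated desilylation cleaves both aryl Si–O bonds, and the acetic acid buffer protonates the phenoxides as they form so that the p-hydroxybenzylic alcohols should not eliminate to quinone methides, while the trans ring fusion that an ether between C7 and C7' would require keeps the diol from cyclising.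

Compound list
1 | 3,3'-oxydipropanoic acid | OC(=O)CCOCCC(=O)O | starting material
2 | 3,3'-oxydipropanoyl dichloride | ClC(=O)CCOCCC(Cl)=O | intermediate
3 | (R)-4-benzyl-1,3-oxazolidin-2-one | O=C1N[C@H](Cc2ccccc2)CO1 | starting material
4 | N-lithio-(R)-4-benzyl-1,3-oxazolidin-2-one (not isolated) | [Li]N1[C@H](Cc2ccccc2)COC1=O | intermediate
5 | (4R,4'R)-3,3'-(3,3'-oxydipropanoyl)bis(4-benzyl-1,3-oxazolidin-2-one) | O=C(CCOCCC(=O)N1[C@H](Cc2ccccc2)COC1=O)N1[C@H](Cc2ccccc2)COC1=O | intermediate
6 | dilithium bis(Z-enolate) of 5 (not isolated) | [Li]O/C(N1[C@H](Cc2ccccc2)COC1=O)=C\COC/C=C(\O[Li])N1[C@H](Cc2ccccc2)COC1=O | intermediate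
7 | (4R,4'R)-3,3'-[(3R,4R)-tetrahydrofuran-3,4-diyldicarbonyl]bis(4-benzyl-1,3-oxazolidin-2-one) | O=C(N1[C@H](Cc2ccccc2)COC1=O)[C@H]1COC[C@@H]1C(=O)N1[C@H](Cc2ccccc2)COC1=O | intermediate
8 | (3R,4R)-N3,N4-dimethoxy-N3,N4-dimethyltetrahydrofuran-3,4-dicarboxamide | CON(C)C(=O)[C@H]1COC[C@@H]1C(=O)N(C)OC | intermediate
9 | 4-bromo-2-methoxyphenol | COc1cc(Br)ccc1O | starting material
10 | (4-bromo-2-methoxyphenoxy)(tert-butyl)dimethylsilane | COc1cc(Br)ccc1O[Si](C)(C)C(C)(C)C | intermediate
11 | [4-(tert-butyldimethylsilyloxy)-3-methoxyphenyl]lithium (not isolated) | [Li]c1ccc(O[Si](C)(C)C(C)(C)C)c(OC)c1 | intermediate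
12 | dilithium bis-hemiaminal adduct of 8 with two units of 11, mixture at the aminal carbons (not isolated) | COc1cc(C(O[Li])(N(C)OC)[C@H]2COC[C@@H]2C(O[Li])(N(C)OC)c2ccc(O[Si](C)(C)C(C)(C)C)c(OC)c2)ccc1O[Si](C)(C)C(C)(C)C | intermediate
13 | (3R,4R)-3,4-bis[4-(tert-butyldimethylsilyloxy)-3-methoxybenzoyl]tetrahydrofuran | COc1cc(C(=O)[C@H]2COC[C@@H]2C(=O)c2ccc(O[Si](C)(C)C(C)(C)C)c(OC)c2)ccc1O[Si](C)(C)C(C)(C)C | intermediate
14 | (S,S)-[(3R,4R)-tetrahydrofuran-3,4-diyl]bis{[4-(tert-butyldimethylsilyloxy)-3-methoxyphenyl]methanol} | COc1cc([C@@H](O)[C@H]2COC[C@@H]2[C@H](O)c2ccc(O[Si](C)(C)C(C)(C)C)c(OC)c2)ccc1O[Si](C)(C)C(C)(C)C | intermediate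
15 | (S,S)-[(3R,4R)-tetrahydrofuran-3,4-diyl]bis[(4-hydroxy-3-methoxyphenyl)methanol] (CNP0157038.3) | COc1cc([C@@H](O)[C@H]2COC[C@@H]2[C@H](O)c2ccc(O)c(OC)c2)ccc1O | target

Total step count: 8.
Longest linear sequence: 7 steps (steps 1, 2, 3, 4, 6, 7 and 8; step 5 prepares aryl bromide 10 on a side branch).

Steps most likely to fail

1. Step 3. The enolates carry a β-ether oxygen, so loss of the tether oxygen by β-elimination can cut the chain before the ring closes. α-Chlorination by CuCl2 or intermolecular coupling can also compete, and facial control in the ring-closing mode may be weaker than in open-chain couplings. The fallback uses known chemistry, sets out from 3 and rejoins the route at 7; it builds the ring by a [3+2] cycloaddition instead of an enolate coupling. Lithio oxazolidinone 4 (from 3 and n-BuLi) is acylated with fumaroyl dichloride to give the fumaroyl bis-imide (4R,4'R)-3,3'-[(E)-but-2-enedioyl]bis(4-benzyl-1,3-oxazolidin-2-one) F1. Chloromethyl (trimethylsilyl)methyl ether and CsF in MeCN generate, by fluoride-induced 1,3-elimination, the parent carbonyl ylide (formaldehyde O-methylide) F2. This should add suprafacially to the E-alkene of F1, so that only trans-3,4-diacyl tetrahydrofurans form: compound 7 and its (3S,4S) diastereomer F3. The two differ as diastereomers because of the auxiliaries and should be separable by chromatography or crystallisation; 7 then continues at step 4.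

2. Step 6. The aryllithium is a strong base. Deprotonation at C3 or C4 of the amide, of the tetrahedral adduct or of the product would epimerise the ring through the cis isomer and, over two events, erode the enantiomeric purity; incomplete second addition is the other risk. The fallback sets out from 7 and rejoins at 13, and is a base-free ketone synthesis. Lithium ethanethiolate (LiSEt, THF, 0 °C) displaces both auxiliaries from 7 to give S,S'-diethyl (3R,4R)-tetrahydrofuran-3,4-bis(carbothioate) F4. Aryllithium 11 is trapped with B(Oi-Pr)3 and hydrolysed to [4-(tert-butyldimethylsilyloxy)-3-methoxyphenyl]boronic acid F5. Liebeskind–Srogl coupling of F4 with F5 (Pd2(dba)3 as the zerovalent palladium source, tri(2-furyl)phosphine, copper thiophene-2-carboxylate CuTC with monovalent copper, THF, 50 °C) should give diketone 13 under neutral conditions.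

3. Step 4. The imide carbonyls are α-branched and vicinal, so the aluminium amide may attack the ring carbonyl of the oxazolidinone and open the auxiliary, or the reaction may stop after one aminolysis. The fallback sets out from 7 and rejoins at 8. Hydrolysis with LiOH and H2O2 in THF–water at 0 °C, which is selective for the exocyclic carbonyl, gives (3R,4R)-tetrahydrofuran-3,4-dicarboxylic acid F6. Amide coupling with MeNH(OMe)·HCl (EDC·HCl, HOBt, N-methylmorpholine, CH2Cl2) then gives 8.

Further compounds
F1 | step 3 | (4R,4'R)-3,3'-[(E)-but-2-enedioyl]bis(4-benzyl-1,3-oxazolidin-2-one) | O=C(/C=C/C(=O)N1[C@H](Cc2ccccc2)COC1=O)N1[C@H](Cc2ccccc2)COC1=O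
F2 | step 3 | parent carbonyl ylide (formaldehyde O-methylide), formed in the flask | [CH2-][O+]=C
F3 | step 3 | (4R,4'R)-3,3'-[(3S,4S)-tetrahydrofuran-3,4-diyldicarbonyl]bis(4-benzyl-1,3-oxazolidin-2-one) | O=C(N1[C@H](Cc2ccccc2)COC1=O)[C@@H]1COC[C@H]1C(=O)N1[C@H](Cc2ccccc2)COC1=O
F4 | step 6 | S,S'-diethyl (3R,4R)-tetrahydrofuran-3,4-bis(carbothioate) | CCSC(=O)[C@H]1COC[C@@H]1C(=O)SCC
F5 | step 6 | [4-(tert-butyldimethylsilyloxy)-3-methoxyphenyl]boronic acid | COc1cc(B(O)O)ccc1O[Si](C)(C)C(C)(C)C
F6 | step 4 | (3R,4R)-tetrahydrofuran-3,4-dicarboxylic acid | OC(=O)[C@H]1COC[C@@H]1C(=O)O
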